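**Plan**

- Retrosynthesis: the three O–benzyl bonds are cut first, then C3–C4 of lactone ring B (leaving a diazoacetate on O1), then the O1–C2 ester bond, then the two ring A–carbon bonds (C4–C4a and the phenethyl link), back to resorcinol, (3,4-dimethoxyphenyl)acetic acid, 3,4-dihydroxybenzoic acid and bromoacetyl bromide.
- Enabling feature: C4 carries catechol ring C and is bonded to C4a of ring A, whose neighbour C8a holds O1. A diazoacetyl unit on O1 (C2, C3) therefore faces the two enantiotopic, doubly benzylic C4–H bonds at the distance of a six-membered ring.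
- Forward: ring A (resorcinol) receives the phenethyl arm (acylation, deoxygenation) and then the aroyl arm. The hydrogen-bonded hydroxyl stays free on tri-O-benzylation, the ketone is reduced to CH2, and the free phenol is converted to the diazoacetate. Ring B then closes by C–H insertion and hydrogenolysis frees the three phenols.
- Stereochemistry: C4 is the only stereocentre. It is set as (R) in the ring B closure by the chiral catalyst pocket selecting the pro-R hydrogen, and nothing afterwards can epimerise it.
- Protection: all three phenols are carried as benzyl ethers, so the last step is a neutral hydrogenolysis that cannot open the lactone.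

Key step: step 8

Remark (assumption): a haem-protein carbene transferase that accepts diazo ester 12 must be obtained by directed evolution from lactone-forming variants. It is a catalyst to be developed, and a chiral dirhodium carboxamidate such as Rh2(5S-MEPY)4 would be the small-molecule stand-in for first screening of 12.

**Step 1**
Reactants: 1 resorcinol; 2 (3,4-dimethoxyphenyl)acetic acid
Product: 3 1-(2,4-dihydroxyphenyl)-2-(3,4-dimethoxyphenyl)ethan-1-one
Conditions: BF3·OEt2 (solvent and promoter), 85 °C; aq. NaOAc work-up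
Reagents that add atoms: none
Why: Friedel–Crafts (Nencki-type) C-acylation of resorcinol by an arylacetic acid in BF3·OEt2 goes para to one hydroxyl and ortho to the other, and stops after one acylation because the chelated ketone deactivates ring A.

**Step 2**
Reactants: 3 1-(2,4-dihydroxyphenyl)-2-(3,4-dimethoxyphenyl)ethan-1-one
Product: 4 4-[2-(3,4-dimethoxyphenyl)ethyl]benzene-1,3-diol
Conditions: Et3SiH (2.5 equiv), TFA, rt
Reagents that add atoms: none
Why: Ionic hydrogenation, in which the protonated aryl ketone and then the para-hydroxybenzyl cation each accept hydride from Et3SiH, so the carbonyl on the electron-rich ring is reduced to CH2 while arenes and methyl ethers are untouched.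

**Step 3**
Reactants: 4 4-[2-(3,4-dimethoxyphenyl)ethyl]benzene-1,3-diol; 5 3,4-dihydroxybenzoic acid
Product: 6 (3,4-dihydroxyphenyl){5-[2-(3,4-dimethoxyphenyl)ethyl]-2,4-dihydroxyphenyl}methanone
Conditions: BF3·OEt2 (solvent and promoter), 100 °C; aq. NaOAc work-up
Reagents that add atoms: none
Why: A second BF3-promoted Friedel–Crafts acylation (O-acylation followed by a Fries-type shift) should go to the one unhindered position of the 4-alkylresorcinol that is ortho to one hydroxyl and para to the other, the dimethoxyphenyl ring D being far less nucleophilic.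

**Step 4**
Reactants: 6 (3,4-dihydroxyphenyl){5-[2-(3,4-dimethoxyphenyl)ethyl]-2,4-dihydroxyphenyl}methanone
Product: 7 [4-(benzyloxy)-5-[2-(3,4-dimethoxyphenyl)ethyl]-2-hydroxyphenyl][3,4-bis(benzyloxy)phenyl]methanone
Conditions: BnBr (3.1 equiv), K2CO3, DMF, rt to 40 °C
Reagents that add atoms: benzyl bromide, BrCc1ccccc1
Why: Williamson etherification in which the hydroxyl ortho to the carbonyl is held in a strong intramolecular hydrogen bond and is the least nucleophilic, so three equivalents of BnBr should alkylate only the other three phenols.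

**Step 5**
Reactants: 7 [4-(benzyloxy)-5-[2-(3,4-dimethoxyphenyl)ethyl]-2-hydroxyphenyl][3,4-bis(benzyloxy)phenyl]methanone
Product: 9 5-(benzyloxy)-2-[3,4-bis(benzyloxy)benzyl]-4-[2-(3,4-dimethoxyphenyl)ethyl]phenol, via ethyl aryl carbonate 8 (not isolated)
Conditions: ClCO2Et, Et3N, THF, 0 °C; filter; NaBH4, THF–H2O, 0 °C to rt
Reagents that add atoms: none
Why: Reductive deoxygenation of an ortho-acylphenol through its ethyl carbonate, in which NaBH4 reduces the ketone, the carbonate shifts to the benzylic oxygen and leaves from the phenoxide to give an ortho-quinone methide, and a second hydride gives the benzylphenol, with benzyl and methyl ethers inert to borohydride.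

**Step 6**
Reactants: 9 5-(benzyloxy)-2-[3,4-bis(benzyloxy)benzyl]-4-[2-(3,4-dimethoxyphenyl)ethyl]phenol; 10 bromoacetyl bromide
Product: 11 5-(benzyloxy)-2-[3,4-bis(benzyloxy)benzyl]-4-[2-(3,4-dimethoxyphenyl)ethyl]phenyl bromoacetate
Conditions: NaHCO3, MeCN, 0 °C
Reagents that add atoms: none
Why: O-acylation of the single free phenol by the acyl bromide, with NaHCO3 as a non-nucleophilic acid scavenger that leaves the alkyl bromide in place.

**Step 7**
Reactants: 11 5-(benzyloxy)-2-[3,4-bis(benzyloxy)benzyl]-4-[2-(3,4-dimethoxyphenyl)ethyl]phenyl bromoacetate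
Product: 12 5-(benzyloxy)-2-[3,4-bis(benzyloxy)benzyl]-4-[2-(3,4-dimethoxyphenyl)ethyl]phenyl diazoacetate
Conditions: TsNHNHTs, DBU, THF, 0 °C
Reagents that add atoms: N,N'-ditosylhydrazine, Cc1ccc(cc1)S(=O)(=O)NNS(=O)(=O)c1ccc(C)cc1
Why: Diazo ester synthesis from a bromoacetate by N-alkylation of N,N'-ditosylhydrazine and two DBU-induced sulfinate eliminations, which runs at 0 °C and should therefore tolerate the aryl ester.

**Step 8**
Reactants: 12 5-(benzyloxy)-2-[3,4-bis(benzyloxy)benzyl]-4-[2-(3,4-dimethoxyphenyl)ethyl]phenyl diazoacetate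
Product: 13 (4R)-7-(benzyloxy)-4-[3,4-bis(benzyloxy)phenyl]-6-[2-(3,4-dimethoxyphenyl)ethyl]chroman-2-one
Conditions: engineered P411-type haem protein (cytochrome P450 BM3 variant with axial serine on the haem b iron, evolved for 12), Na2S2O4 (cat.), KH2PO4/K2HPO4 buffer pH 7.4, 10% EtOH, anaerobic, rt
Reagents that add atoms: none
Why: Proposed new method: the ferrous haem is expected to take up the diazo ester, lose N2 and form an electrophilic iron carbene at C3, which attacks one C4–H bond of the diarylmethane by hydrogen-atom abstraction and radical rebound (or a concerted, hydride-transfer-like insertion), so that C3–C4 forms with retention at C4. The closest known reaction types are lactone-forming intramolecular benzylic C–H insertions of diazo esters by engineered haem-protein carbene transferases and by chiral dirhodium carboxamidates; an aryl diazoacetate reaching a diarylmethane C–H in this way has not been shown. Ring B closes as a six-membered lactone by 1,6-insertion, its atoms being O1, C2, C3, C4, C4a and C8a with ring A as the ortho-fused backbone. The C4 stereocentre is controlled by the protein, whose active site must present the pro-R hydrogen of the CH2 group to the carbene to give the (R) lactone, and directed evolution is the means of reaching that selectivity. The step also needs site selectivity over attack on the aromatic C8–H (benzofuranone formation), Buchner-type addition to ring A or ring C and O–H insertion into water; the substrate helps because the C4–H bonds are doubly benzylic and para to the C7 and C4' benzyloxy groups, hence weak and hydridic, and because the ortho relationship of ester oxygen and benzyl group holds them within reach of C3.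

**Step 9**
Reactants: 13 (4R)-7-(benzyloxy)-4-[3,4-bis(benzyloxy)phenyl]-6-[2-(3,4-dimethoxyphenyl)ethyl]chroman-2-one
Product: 14 (4R)-4-(3,4-dihydroxyphenyl)-6-[2-(3,4-dimethoxyphenyl)ethyl]-7-hydroxychroman-2-one
Conditions: H2 (1 atm), Pd/C (10% Pd on carbon), EtOAc, rt
Reagents that add atoms: none
Why: Hydrogenolysis of the three benzyl aryl ethers under neutral conditions in a non-alcoholic solvent should leave the aryl lactone, the methyl ethers and the C4 stereocentre (a C–H centre with no heteroatom bond to cleave) unchanged.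

**Compound list**

1 | resorcinol | Oc1cccc(O)c1 | starting material
2 | (3,4-dimethoxyphenyl)acetic acid | COc1ccc(CC(=O)O)cc1OC | starting material
3 | 1-(2,4-dihydroxyphenyl)-2-(3,4-dimethoxyphenyl)ethan-1-one | COc1ccc(CC(=O)c2ccc(O)cc2O)cc1OC | intermediate
4 | 4-[2-(3,4-dimethoxyphenyl)ethyl]benzene-1,3-diol | COc1ccc(CCc2ccc(O)cc2O)cc1OC | intermediate
5 | 3,4-dihydroxybenzoic acid | OC(=O)c1ccc(O)c(O)c1 | starting material
6 | (3,4-dihydroxyphenyl){5-[2-(3,4-dimethoxyphenyl)ethyl]-2,4-dihydroxyphenyl}methanone | COc1ccc(CCc2cc(C(=O)c3ccc(O)c(O)c3)c(O)cc2O)cc1OC | intermediate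
7 | [4-(benzyloxy)-5-[2-(3,4-dimethoxyphenyl)ethyl]-2-hydroxyphenyl][3,4-bis(benzyloxy)phenyl]methanone | COc1ccc(CCc2cc(C(=O)c3ccc(OCc4ccccc4)c(OCc4ccccc4)c3)c(O)cc2OCc2ccccc2)cc1OC | intermediate
8 | 5-(benzyloxy)-2-[3,4-bis(benzyloxy)benzoyl]-4-[2-(3,4-dimethoxyphenyl)ethyl]phenyl ethyl carbonate (not isolated) | CCOC(=O)Oc1cc(OCc2ccccc2)c(CCc2ccc(OC)c(OC)c2)cc1C(=O)c1ccc(OCc2ccccc2)c(OCc2ccccc2)c1 | intermediate
9 | 5-(benzyloxy)-2-[3,4-bis(benzyloxy)benzyl]-4-[2-(3,4-dimethoxyphenyl)ethyl]phenol | Oc1cc(OCc2ccccc2)c(CCc2ccc(OC)c(OC)c2)cc1Cc1ccc(OCc2ccccc2)c(OCc2ccccc2)c1 | intermediate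
10 | bromoacetyl bromide | BrCC(Br)=O | starting material
11 | 5-(benzyloxy)-2-[3,4-bis(benzyloxy)benzyl]-4-[2-(3,4-dimethoxyphenyl)ethyl]phenyl bromoacetate | BrCC(=O)Oc1cc(OCc2ccccc2)c(CCc2ccc(OC)c(OC)c2)cc1Cc1ccc(OCc2ccccc2)c(OCc2ccccc2)c1 | intermediate
12 | 5-(benzyloxy)-2-[3,4-bis(benzyloxy)benzyl]-4-[2-(3,4-dimethoxyphenyl)ethyl]phenyl diazoacetate | [N-]=[N+]=CC(=O)Oc1cc(OCc2ccccc2)c(CCc2ccc(OC)c(OC)c2)cc1Cc1ccc(OCc2ccccc2)c(OCc2ccccc2)c1 | intermediate
13 | (4R)-7-(benzyloxy)-4-[3,4-bis(benzyloxy)phenyl]-6-[2-(3,4-dimethoxyphenyl)ethyl]chroman-2-one | O=C1C[C@H](c2ccc(OCc3ccccc3)c(OCc3ccccc3)c2)c2cc(CCc3ccc(OC)c(OC)c3)c(OCc3ccccc3)cc2O1 | intermediate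
14 | (4R)-4-(3,4-dihydroxyphenyl)-6-[2-(3,4-dimethoxyphenyl)ethyl]-7-hydroxychroman-2-one | COc1ccc(CCc2cc3c(cc2O)OC(=O)C[C@@H]3c2ccc(O)c(O)c2)cc1OC | target

**Step count and risks**

Total step count: 9. Longest linear sequence: 9 steps (1 to 14).

Steps most likely to fail:

1. Step 8. The protein may fail to bind so large a substrate, or the carbene may be diverted into attack on the aromatic C8–H, arene addition, O–H insertion into water or hydrolysis of the aryl ester before carbene formation. Discrimination between the two enantiotopic hydrogens may also be poor. Fallback with known chemistry, setting out from 4 and returning at 13: ZnCl2-promoted condensation of 4 with ethyl propiolate (Pechmann-type hydroarylation and lactonisation, dioxane, 100 °C) should give 6-[2-(3,4-dimethoxyphenyl)ethyl]-7-hydroxy-2H-chromen-2-one F1. Benzylation (BnBr, K2CO3, DMF) should give 7-(benzyloxy)-6-[2-(3,4-dimethoxyphenyl)ethyl]-2H-chromen-2-one F2. Rhodium-catalysed asymmetric 1,4-addition of 3,4-bis(benzyloxy)phenylboronic acid (Hayashi–Miyaura reaction; Rh(acac)(C2H4)2, (R)-Segphos, dioxane–H2O, 60 °C) would then form the C4–ring C bond under ligand control and deliver 13. The Segphos enantiomer is the one that adds the aryl group to the face giving (R), expected to be (R)-Segphos by analogy with 4-aryl additions to simple coumarins.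

2. Step 3. C-acylation by the electron-rich, unprotected catechol acid may be sluggish, with O-acylation or acylation at the position between the two hydroxyls competing. Fallback setting out from 4 and returning at 9 (it replaces steps 3 to 5): Vilsmeier–Haack formylation of 4 (POCl3, DMF, MeCN; aqueous hydrolysis) should give 5-[2-(3,4-dimethoxyphenyl)ethyl]-2,4-dihydroxybenzaldehyde F3. Selective etherification of the non-chelated hydroxyl (BnBr, NaHCO3, MeCN) should give 4-(benzyloxy)-5-[2-(3,4-dimethoxyphenyl)ethyl]-2-hydroxybenzaldehyde F4. Addition of [3,4-bis(benzyloxy)phenyl]magnesium bromide F5 (made from 4-bromo-1,2-bis(benzyloxy)benzene and Mg in THF, 2.2 equiv) should give racemic 5-(benzyloxy)-2-{[3,4-bis(benzyloxy)phenyl](hydroxy)methyl}-4-[2-(3,4-dimethoxyphenyl)ethyl]phenol F6. Ionic hydrogenation of this benzhydrol (Et3SiH, TFA, CH2Cl2, 0 °C) would remove the hydroxyl and its stereocentre to give 9.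

3. Step 7. The activated aryl ester may be cleaved by DBU or sulfinate before the diazo group has formed, or the aryl diazoacetate may decompose under the basic conditions. Fallback setting out from 9 and returning at 12 (it replaces steps 6 and 7): acylation of 9 with glyoxylic acid chloride p-toluenesulfonylhydrazone (N,N-dimethylaniline, CH2Cl2, 0 °C) should give 5-(benzyloxy)-2-[3,4-bis(benzyloxy)benzyl]-4-[2-(3,4-dimethoxyphenyl)ethyl]phenyl (2E)-{2-[(4-methylphenyl)sulfonyl]hydrazinylidene}acetate F7. Treating it in the same flask with Et3N would expel sulfinate in a Bamford–Stevens-type fragmentation and give 12, so the diazo nitrogen arrives as a preformed hydrazone and no alkyl bromide or amidine base is needed.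

**Further compounds**

F1 | step 8 | 6-[2-(3,4-dimethoxyphenyl)ethyl]-7-hydroxy-2H-chromen-2-one | O=C1C=Cc2cc(CCc3ccc(OC)c(OC)c3)c(O)cc2O1
F2 | step 8 | 7-(benzyloxy)-6-[2-(3,4-dimethoxyphenyl)ethyl]-2H-chromen-2-one | O=C1C=Cc2cc(CCc3ccc(OC)c(OC)c3)c(OCc3ccccc3)cc2O1
F3 | step 3 | 5-[2-(3,4-dimethoxyphenyl)ethyl]-2,4-dihydroxybenzaldehyde | O=Cc1cc(CCc2ccc(OC)c(OC)c2)c(O)cc1O
F4 | step 3 | 4-(benzyloxy)-5-[2-(3,4-dimethoxyphenyl)ethyl]-2-hydroxybenzaldehyde | O=Cc1cc(CCc2ccc(OC)c(OC)c2)c(OCc2ccccc2)cc1O
F5 | step 3 | [3,4-bis(benzyloxy)phenyl]magnesium bromide | Br[Mg]c1ccc(OCc2ccccc2)c(OCc2ccccc2)c1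
F6 | step 3 | 5-(benzyloxy)-2-{[3,4-bis(benzyloxy)phenyl](hydroxy)methyl}-4-[2-(3,4-dimethoxyphenyl)ethyl]phenol (racemic) | OC(c1ccc(OCc2ccccc2)c(OCc2ccccc2)c1)c1cc(CCc2ccc(OC)c(OC)c2)c(OCc2ccccc2)cc1O
F7 | step 7 | 5-(benzyloxy)-2-[3,4-bis(benzyloxy)benzyl]-4-[2-(3,4-dimethoxyphenyl)ethyl]phenyl (2E)-{2-[(4-methylphenyl)sulfonyl]hydrazinylidene}acetate | Cc1ccc(cc1)S(=O)(=O)N/N=C/C(=O)Oc1cc(OCc2ccccc2)c(CCc2ccc(OC)c(OC)c2)cc1Cc1ccc(OCc2ccccc2)c(OCc2ccccc2)c1
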